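All runs are simulated with constants of no real substance; noise was put on by code.

The easy step comes first: monomer in chains is what free monomer has lost, so one number tells how far a flask has gone, the logarithm of charged over left.

in all of them: free monomer 1.1 M

| charge | transfer agent | initiator | temperature | remark | time |
|---|---|---|---|---|---|
| Sunday's | 0.33 M | 15 mM | −5 °C | run made earlier |  |
| Monday's | 0.33 M | 24 mM | 12 °C | run made earlier |  |
| midnight | 0.330 M | 11 mM | 25 °C |  | 8.0 min |
| dusk | 0.330 M | 11 mM | 0 °C |  | 8.0 min |

| run | time / min | monomer in chains / % | free monomer / % |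
|---|---|---|---|
| Sunday's | 4.00 | 1.9 | 99.5 |
| Sunday's | 6.00 | 2.6 | 97.9 |
| Sunday's | 8.00 | 4.5 | 95.2 |
| Sunday's | 20.0 | 19.9 | 80.1 |
| Sunday's | 25.0 | 26.9 | 72.6 |
| Sunday's | 40.0 | 47.6 | 51.6 |
| Monday's | 1.33 | 2.6 | 97.0 |
| Monday's | 4.00 | 14.7 | 84.1 |
| Monday's | 6.00 | 30.1 | 69.6 |
| Monday's | 10.0 | 53.9 | 46.5 |
| Monday's | 15.0 | 73.4 | 27.0 |
| Monday's | 20.0 | 83.5 | 16.6 |

(each reading ± 0.5 percentage points)

- the flask that comes out highest in amount of monomer in chains, in percent of the free monomer charged, or "all alike" when all lie within 1.5 percentage points (midnight / dusk / all alike)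
- monomer in chains at the end, in percent of the free monomer charged, midnight
- monomer in chains at the end, in percent of the free monomer charged, dusk

I start with growth by itself, supposing that living ends add free monomer at a steady level. That is pseudo-first-order, so the logarithm climbs straight, and I assume its slope scales with the initiator charged. The late slopes read 0.0228 min⁻¹ in Sunday's run and 0.103 min⁻¹ in Monday's. Taken per initiator charged and carried along 1/T, with 38.9 kJ mol⁻¹, they put midnight at 53.8% and dusk at 16.8%.

Now I add the start-up, the step in which initiator makes living ends. Over its first 8.00 min, Sunday's run has a mean slope of 0.00615 min⁻¹, which is 27.0% of its late slope. Monday's, taken from the readings either side of that time, has 0.0705 min⁻¹, or 68.4%. So I replace the curve by its mean over the time asked. The logarithm divided by time and by initiator charged reads 0.410 L mol⁻¹ min⁻¹ on Sunday and 2.94 L mol⁻¹ min⁻¹ on Monday, a rise worth 73.7 kJ mol⁻¹, steeper than the late slopes gave. Extrapolated, this gives at 25 °C my mean growth constant 11.4 L mol⁻¹ min⁻¹, and at 0 °C 0.750 L mol⁻¹ min⁻¹. I commit to 63.3% at midnight and 6.39% at dusk.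

Transfer and the resting dimer come last, and I can add no number for them. Monday's slope reads 0.101 min⁻¹ early and 0.0973 min⁻¹ late, alike within the scatter, and the two runs change initiator and temperature together. I leave both inside the mean constant as those runs hold them.

The forecast names midnight, with 43% at midnight and 6.5% at dusk, and says: “Only a slight decline suggests weak transfer.” We agree on the order and on dusk, but at midnight my figure is higher than the forecast's.

The simulation puts midnight highest, with 62.2% at midnight and 7.27% at dusk.

    free monomer + initiator → living end + monomer in chains (k = 0.0560 L mol⁻¹ s⁻¹, Ea = 41.0 kJ mol⁻¹)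
    living end + transfer agent → dead chain (kL = 0.00910 L mol⁻¹ s⁻¹, Ea = 59.0 kJ mol⁻¹)
    2 initiator ⇌ resting dimer, settled at all times (K = 3200 L mol⁻¹, ΔH = −26.0 kJ mol⁻¹)
    free monomer + living end → monomer in chains + living end, rate k4*[living end]*[free monomer] (k = 0.400 L mol⁻¹ s⁻¹, Ea = 48.0 kJ mol⁻¹)
    (constants at 25 °C)

What temperature does to the growth step is the largest single effect in the gap of 55 percentage points between midnight and dusk: without it the gap is 9 points. Read back from midnight, the mean growth constant is 11.0 L mol⁻¹ min⁻¹, against the 11.4 L mol⁻¹ min⁻¹ carried. For the same flask as midnight charged with 0.0027 M of initiator, the carried constant gives 21.8% monomer in chains, and that flask holds 23.0%.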